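## Retrosynthetic overview

- **Numbering.** Rings A and B carry labdane numbers (C1–C10; C17 = CH3 on C8, C18 = CH2OH and C19 = CH3 on C4, C20 = CH3 on C10). The chain is C11, C12, C13(=C16H2), C14(OH), C15(OH). The lactone ring is O1′, C2′(=O), C3′, C4′(CH3), C5′.
- **Key disconnection C14–C15.** The enabling feature is the exocyclic methylene C13=C16 next to carbinol C14. The unit C16H2=C13–C14(OH) is the retron of an allylboration. At the aldehyde level it is a 2-alkylacrolein whose C16=C13–C14=O array accepts a diboron 1,4, which makes C14 nucleophilic.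
- **Lactone partner.** C15 plus ring atoms O1′ and C2′–C5′ map onto 3-methylfuran-2-carbaldehyde, a non-enolisable stand-in for the configurationally labile 5-formylbutenolide.
- **Enal partner.** It comes from (+)-larixol, which supplies rings A and B and C5, C6, C9 and C10. The changes are side-chain cleavage, hydration at C8, 6α-OH-directed C18–H silylation/oxidation, and Shapiro formylation.
- **Ring order.** Rings A and B come from the pool. A temporary tetrahydropyran ketal (C8–O–C13) and an oxasilinane (O6–Si–C18) are made and opened. The furan ring is opened by singlet oxygen and re-closed last as the butenolide, after ketone reduction sets C5′.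

Key step: step 9

Remark: (+)-larixol and 3-methylfuran-2-carbaldehyde are taken as purchasable. The ketal centre C13 is drawn as the anomerically favoured epimer. The endoperoxide bridgeheads and the lactol carbon are expected as epimer mixtures, are drawn without configuration, and vanish later.

## Route

Step 1
Reactants: 1 (+)-larixol
Product: 2 6α-hydroxy-14,15-dinorlabd-8(17)-en-13-one
Conditions: KMnO4, BnEt3NCl (cat.), CH2Cl2, 0 °C to rt
Reagents that add atoms: none
Why: Permanganate degradation of a tertiary vinyl carbinol (dihydroxylation, glycol cleavage, oxidative decarboxylation) is the classical labdane side-chain cleavage to the C13 methyl ketone, should spare the hindered C8=C17 alkene and the secondary 6α-OH under cold phase-transfer conditions, and creates no stereocentre.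

Step 2
Reactants: 2 6α-hydroxy-14,15-dinorlabd-8(17)-en-13-one
Product: 3 6α,8α-dihydroxy-14,15-dinorlabdan-13-one
Conditions: Co(acac)2 (cat.), PhSiH3, O2 (1 atm), THF, rt
Reagents that add atoms: dioxygen, O=O
Why: In this Mukaiyama hydration a cobalt hydride transfers H to C17, and the tertiary C8 radical should take up O2 from the α face, opposite the axial C20 methyl, which places the hydroxyl 8α (equatorial) and C17 β (axial) while ketone and alcohol stay inert.

Step 3
Reactants: 3 6α,8α-dihydroxy-14,15-dinorlabdan-13-one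
Product: 4 (13S)-8α,13-epoxy-13-methoxy-14,15-dinorlabdan-6α-ol (cyclic methyl ketal)
Conditions: MeOH, PPTS (cat.), 3 Å MS, rt
Reagents that add atoms: methanol, CO
Why: Acid-catalysed mixed ketalisation (6-exo attack of the 8α-OH on C13, then exchange with methanol) closes a temporary tetrahydropyran ring that masks ketone and tertiary alcohol at once, and the transient C13 centre is under thermodynamic control (anomeric effect, methoxy axial) and is erased in step 5.

Step 4
Reactants: 4 cyclic methyl ketal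
Product: 6 oxasilinane-bridged ketal (O6–SiEt2–C18), via hydridosilyl ether 5 (not isolated)
Conditions: Et2SiH2, [Ir(cod)OMe]2 (cat.), THF, rt; evaporate; [Rh(cod)Cl]2 (cat.), Xantphos, norbornene, THF, 100 °C
Reagents that add atoms: diethylsilane, CC[SiH2]CC
Why: This is dehydrogenative O-silylation followed by hydroxyl-directed intramolecular C–H silylation, in which the γ-carbons C4, C8 and C10 carry no hydrogen so only a δ-methyl can react, and the equatorial 6α-O–Si–H reaches only the equatorial 4α-methyl (C18), closing the six-membered oxasilinane and making C4 stereogenic with CH2Si α and C19 β.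

Step 5
Reactants: 6 oxasilinane-bridged ketal
Product: 8 6α,8α,18-trihydroxy-14,15-dinorlabdan-13-one, via ketal diol 7 (not isolated)
Conditions: H2O2, KHCO3, KF, THF/MeOH, 50 °C; then aq. HCl, THF, rt
Reagents that add atoms: hydrogen peroxide, OO; water, O
Why: Tamao–Fleming oxidation turns C18–Si into C18–OH without touching a stereocentre, and aqueous acid then hydrolyses the mixed ketal back to the C13 ketone and the 8α-OH.

Step 6
Reactants: 8 6α,8α,18-trihydroxy-14,15-dinorlabdan-13-one
Product: 9 6α,8α,18-tris(triethylsilyloxy)-14,15-dinorlabdan-13-one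
Conditions: TESOTf, 2,6-lutidine, CH2Cl2, −78 to 0 °C
Reagents that add atoms: triethylsilyl triflate, CC[Si](CC)(CC)OS(=O)(=O)C(F)(F)F
Why: Silyl triflate with a hindered pyridine base should protect the primary, secondary and tertiary hydroxyls in one operation faster than it enolises the ketone at low temperature.

Step 7
Reactants: 9 tris-TES methyl ketone
Product: 10 (E)-2,4,6-triisopropylbenzenesulfonylhydrazone of 9
Conditions: 2,4,6-iPr3C6H2SO2NHNH2, THF, rt
Reagents that add atoms: 2,4,6-triisopropylbenzenesulfonohydrazide, CC(C)c1cc(C(C)C)c(S(=O)(=O)NN)c(C(C)C)c1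
Why: Uncatalysed hydrazone condensation of a methyl ketone leaves the silyl ethers intact and should favour, for steric reasons, the isomer with the sulfonamide nitrogen on the methyl side.

Step 8
Reactants: 10 trisylhydrazone
Product: 12 6α,8α,18-tris(triethylsilyloxy)-15-norlabd-13(16)-en-14-al, via vinyllithium 11 (not isolated)
Conditions: n-BuLi, THF, −78 to 0 °C; DMF, −78 °C to rt; H2O
Reagents that add atoms: N,N-dimethylformamide, CN(C)C=O
Why: In this Shapiro reaction syn-directed deprotonation at the methyl group, then loss of sulfinate and N2, gives the less substituted vinyllithium, which DMF formylates to the 2-substituted acrolein.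

Step 9
Reactants: 12 enal; 13 bis(pinacolato)diboron; 14 3-methylfuran-2-carbaldehyde
Product: 17 (14S,15R)-syn-diol furan, via boryloxyallylboronate 15 (not isolated), via bis(borate) adduct 16 (not isolated)
Conditions: 13, Pt(PPh3)2(C2H4) (cat.), toluene, 80 °C; then 14, (R)-TRIP [(R)-3,3′-bis(2,4,6-triisopropylphenyl)-1,1′-binaphthyl-2,2′-diyl hydrogen phosphate] (cat.), 4 Å MS, −30 to 0 °C; aq. NaHCO3
Reagents that add atoms: none
Why: Proposed new method: zerovalent platinum inserts into the B–B bond of 13 and transfers both boryl groups 1,4 to the s-cis C16=C13–C14=O array of 12, so that 15 is at once an enol borate and an allylboronate whose γ-carbon is the former carbonyl carbon C14, now nucleophilic, with its oxygen locked cis to the CH2–B group. Aldehyde 14 then reacts through a closed six-membered Zimmerman–Traxler chair at the carbon-bound boron (phosphoric acid hydrogen-bonded to a pinacol oxygen), which forms C14–C15, returns the double bond to C13=C16 and leaves both oxygens as borates that the work-up frees. The closest known reaction types are the platinum-catalysed 1,4-diboration of enones and enals and the chiral-phosphoric-acid-catalysed addition of (Z)-γ-alkoxyallyl pinacolboronates to aldehydes, which gives syn-1,2-diol derivatives, but their combination with a boryloxy group in place of alkoxy and a 2-alkyl branch has not been shown. No ring is closed; the syn relation C14/C15 follows from the cis enol oxygen sitting axial in the chair, and the absolute sense (14S,15R) from the catalyst, (R)-TRIP being the enantiomer expected, by analogy with allyl and crotyl transfer to aryl aldehydes, to open the Re face of 14, while the decalin stereocentres are too remote to interfere. The step needs 1,4- over 1,2-diboration, secured by the s-cis enal binding on platinum, and allyl transfer from C14 over aldol attack from C13, secured because the oxygen-bound boron carries three oxygens and is hardly Lewis acidic and because attack through C13 would build a quaternary centre. Aldehyde 14 has no α-hydrogen and can neither enolise nor epimerise, which is why the lactone ring is carried through this step as a furan.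

Step 10
Reactants: 17 syn-diol furan
Product: 18 penta-TES furan (14,15-bis-TES ether of 17)
Conditions: TESCl, imidazole, DMAP (cat.), DMF, rt
Reagents that add atoms: chlorotriethylsilane, CC[Si](Cl)(CC)CC
Why: Standard non-acidic silylation of two secondary alcohols keeps the furfurylic C15–O bond intact and installs a non-chelating oxygen substituent at C15 for step 13.

Step 11
Reactants: 18 penta-TES furan
Product: 20 γ-hydroxybutenolide, via furan endoperoxide 19 (not isolated)
Conditions: O2, tetraphenylporphyrin (cat.), visible light, iPr2NEt, CH2Cl2, −78 °C to rt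
Reagents that add atoms: dioxygen, O=O
Why: [4+2] cycloaddition of singlet oxygen to the electron-rich furan should far outrun the ene reaction of the 1,1-disubstituted C13=C16 alkene, and Kornblum–DeLaMare fragmentation at the only bridgehead C–H (C2′) makes C2′ the lactone carbonyl and C5′ the lactol carbon.

Step 12
Reactants: 20 γ-hydroxybutenolide
Product: 21 methyl (Z)-4-oxo-2-enoate (open keto ester)
Conditions: TMSCHN2, toluene/MeOH, 0 °C
Reagents that add atoms: (trimethylsilyl)diazomethane, C[Si](C)(C)C=[N+]=[N-]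
Why: Diazoalkane O-methylation drains the ring–chain equilibrium through the open carboxylic acid under neutral conditions, which should preserve the (Z)-alkene and the enolisable C15 centre.

Step 13
Reactants: 21 methyl (Z)-4-oxo-2-enoate
Product: 23 penta-TES butenolide, via hydroxy ester 22 (not isolated)
Conditions: (R)-Me-CBS oxazaborolidine, catecholborane, toluene, −78 °C; MeOH, aq. NaHCO3; SiO2
Reagents that add atoms: none
Why: This 1,2-selective Corey–Bakshi–Shibata reduction sets C5′ (R) on the ketone face chosen both by the catalyst (alkenyl branch as the large group) and by the Felkin–Anh model (hydride anti to the C15–O bond, giving the 15,5′-syn relation), and the (Z)-γ-hydroxy ester then closes the butenolide by 5-exo-trig lactonisation.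

Step 14
Reactants: 23 penta-TES butenolide
Product: 24 CNP0301623.1 (target)
Conditions: HF·pyridine, pyridine, THF, 0 °C to rt
Reagents that add atoms: none
Why: Buffered fluoride cleavage of all five triethylsilyl ethers should neither dehydrate the tertiary and allylic alcohols, nor epimerise C5′, nor open the lactone.

## Compound list

1 | (+)-larixol, (13S)-labda-8(17),14-diene-6α,13-diol | C=C[C@@](C)(O)CC[C@@H]1[C@@]2(C)CCCC(C)(C)[C@@H]2[C@@H](O)CC1=C | starting material
2 | 6α-hydroxy-14,15-dinorlabd-8(17)-en-13-one | CC(=O)CC[C@@H]1[C@@]2(C)CCCC(C)(C)[C@@H]2[C@@H](O)CC1=C | intermediate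
3 | 6α,8α-dihydroxy-14,15-dinorlabdan-13-one | CC(=O)CC[C@@H]1[C@@]2(C)CCCC(C)(C)[C@@H]2[C@@H](O)C[C@@]1(C)O | intermediate
4 | (13S)-8α,13-epoxy-13-methoxy-14,15-dinorlabdan-6α-ol | CO[C@]1(C)CC[C@@H]2[C@@]3(C)CCCC(C)(C)[C@@H]3[C@@H](O)C[C@@]2(C)O1 | intermediate
5 | 6-O-diethyl(hydrido)silyl ether of 4 | CO[C@]1(C)CC[C@@H]2[C@@]3(C)CCCC(C)(C)[C@@H]3[C@@H](O[SiH](CC)CC)C[C@@]2(C)O1 | intermediate
6 | oxasilinane-bridged ketal (ring O6–SiEt2–C18–C4–C5–C6) | CO[C@]1(C)CC[C@@H]2[C@@]3(C)CCC[C@@](C)(C[Si]4(CC)CC)[C@@H]3[C@@H](O4)C[C@@]2(C)O1 | intermediate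
7 | (13S)-8α,13-epoxy-13-methoxy-14,15-dinorlabdane-6α,18-diol | CO[C@]1(C)CC[C@@H]2[C@@]3(C)CCC[C@@](C)(CO)[C@@H]3[C@@H](O)C[C@@]2(C)O1 | intermediate
8 | 6α,8α,18-trihydroxy-14,15-dinorlabdan-13-one | CC(=O)CC[C@@H]1[C@@]2(C)CCC[C@@](C)(CO)[C@@H]2[C@@H](O)C[C@@]1(C)O | intermediate
9 | 6α,8α,18-tris(triethylsilyloxy)-14,15-dinorlabdan-13-one | CC(=O)CC[C@@H]1[C@@]2(C)CCC[C@@](C)(CO[Si](CC)(CC)CC)[C@@H]2[C@@H](O[Si](CC)(CC)CC)C[C@@]1(C)O[Si](CC)(CC)CC | intermediate
10 | (E)-2,4,6-triisopropylbenzenesulfonylhydrazone of 9 | C/C(CC[C@@H]1[C@@]2(C)CCC[C@@](C)(CO[Si](CC)(CC)CC)[C@@H]2[C@@H](O[Si](CC)(CC)CC)C[C@@]1(C)O[Si](CC)(CC)CC)=N\NS(=O)(=O)c1c(C(C)C)cc(C(C)C)cc1C(C)C | intermediate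
11 | 13-lithio-13(16)-ene (vinyllithium) | [Li]C(=C)CC[C@@H]1[C@@]2(C)CCC[C@@](C)(CO[Si](CC)(CC)CC)[C@@H]2[C@@H](O[Si](CC)(CC)CC)C[C@@]1(C)O[Si](CC)(CC)CC | intermediate
12 | 6α,8α,18-tris(triethylsilyloxy)-15-norlabd-13(16)-en-14-al | C=C(CC[C@@H]1[C@@]2(C)CCC[C@@](C)(CO[Si](CC)(CC)CC)[C@@H]2[C@@H](O[Si](CC)(CC)CC)C[C@@]1(C)O[Si](CC)(CC)CC)C=O | intermediate
13 | bis(pinacolato)diboron | CC1(C)OB(OC1(C)C)B1OC(C)(C)C(C)(C)O1 | starting material
14 | 3-methylfuran-2-carbaldehyde | Cc1ccoc1C=O | starting material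
15 | γ-(boryloxy)allylboronate (C16–Bpin, C14–OBpin, oxygen cis to CH2B) | CC1(C)OB(C/C(CC[C@@H]2[C@@]3(C)CCC[C@@](C)(CO[Si](CC)(CC)CC)[C@@H]3[C@@H](O[Si](CC)(CC)CC)C[C@@]2(C)O[Si](CC)(CC)CC)=C\OB2OC(C)(C)C(C)(C)O2)OC1(C)C | intermediate
16 | 14,15-bis(O-Bpin) adduct | C=C(CC[C@@H]1[C@@]2(C)CCC[C@@](C)(CO[Si](CC)(CC)CC)[C@@H]2[C@@H](O[Si](CC)(CC)CC)C[C@@]1(C)O[Si](CC)(CC)CC)[C@H](OB1OC(C)(C)C(C)(C)O1)[C@@H](OB1OC(C)(C)C(C)(C)O1)c1occc1C | intermediate
17 | (14S,15R)-15-(3-methylfuran-2-yl)-14,15-diol, tris-TES | C=C(CC[C@@H]1[C@@]2(C)CCC[C@@](C)(CO[Si](CC)(CC)CC)[C@@H]2[C@@H](O[Si](CC)(CC)CC)C[C@@]1(C)O[Si](CC)(CC)CC)[C@H](O)[C@@H](O)c1occc1C | intermediate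
18 | penta-TES furan | C=C(CC[C@@H]1[C@@]2(C)CCC[C@@](C)(CO[Si](CC)(CC)CC)[C@@H]2[C@@H](O[Si](CC)(CC)CC)C[C@@]1(C)O[Si](CC)(CC)CC)[C@H](O[Si](CC)(CC)CC)[C@@H](O[Si](CC)(CC)CC)c1occc1C | intermediate
19 | furan endoperoxide (2,3,7-trioxabicyclo[2.2.1]heptene, both faces) | C=C(CC[C@@H]1[C@@]2(C)CCC[C@@](C)(CO[Si](CC)(CC)CC)[C@@H]2[C@@H](O[Si](CC)(CC)CC)C[C@@]1(C)O[Si](CC)(CC)CC)[C@H](O[Si](CC)(CC)CC)[C@@H](O[Si](CC)(CC)CC)C12OOC(O1)C=C2C | intermediate
20 | 5′-hydroxy-4′-methylbutenolide (lactol epimers, in equilibrium with the open keto acid) | C=C(CC[C@@H]1[C@@]2(C)CCC[C@@](C)(CO[Si](CC)(CC)CC)[C@@H]2[C@@H](O[Si](CC)(CC)CC)C[C@@]1(C)O[Si](CC)(CC)CC)[C@H](O[Si](CC)(CC)CC)[C@@H](O[Si](CC)(CC)CC)C1(O)OC(=O)C=C1C | intermediate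
21 | methyl (Z)-3-methyl-4-oxo-2-enoate (C5′ ketone) | C=C(CC[C@@H]1[C@@]2(C)CCC[C@@](C)(CO[Si](CC)(CC)CC)[C@@H]2[C@@H](O[Si](CC)(CC)CC)C[C@@]1(C)O[Si](CC)(CC)CC)[C@H](O[Si](CC)(CC)CC)[C@@H](O[Si](CC)(CC)CC)C(=O)/C(C)=C\C(=O)OC | intermediate
22 | methyl (Z,5′R)-4-hydroxy-3-methyl-2-enoate | C=C(CC[C@@H]1[C@@]2(C)CCC[C@@](C)(CO[Si](CC)(CC)CC)[C@@H]2[C@@H](O[Si](CC)(CC)CC)C[C@@]1(C)O[Si](CC)(CC)CC)[C@H](O[Si](CC)(CC)CC)[C@@H](O[Si](CC)(CC)CC)[C@H](O)/C(C)=C\C(=O)OC | intermediate
23 | penta-TES butenolide | C=C(CC[C@@H]1[C@@]2(C)CCC[C@@](C)(CO[Si](CC)(CC)CC)[C@@H]2[C@@H](O[Si](CC)(CC)CC)C[C@@]1(C)O[Si](CC)(CC)CC)[C@H](O[Si](CC)(CC)CC)[C@@H](O[Si](CC)(CC)CC)[C@@H]1OC(=O)C=C1C | intermediate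
24 | CNP0301623.1 | C=C(CC[C@@H]1[C@@]2(C)CCC[C@@](C)(CO)[C@@H]2[C@@H](O)C[C@@]1(C)O)[C@H](O)[C@@H](O)[C@@H]1OC(=O)C=C1C | target

## Step count and risks

Total step count: 14. Longest linear sequence: 14 (1 to 24).

### Steps most likely to fail

**Step 9 (Proposed new method).**
- What may go wrong: the enal may dimerise thermally or undergo 1,2-diboration; the acid catalyst may protonate the enol borate; C13 may attack in an aldol sense; the β-branched reagent may transfer sluggishly; facial control may be weak or opposite (the other catalyst enantiomer would address only this last point).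
- Fallback by known chemistry, setting out from 12:
  - iBu2AlH in CH2Cl2 at −78 °C gives the allylic alcohol F1.
  - MOMCl and iPr2NEt give the methoxymethyl ether F2.
  - α-Lithiation with s-BuLi in THF at −78 °C gives the chelated (Z)-alkoxyallyllithium. Transfer to (+)-Ipc2BOMe (from (−)-α-pinene), BF3·OEt2 and addition of 14, then NaOH/H2O2, is the established diisopinocampheylborane (Z)-γ-alkoxyallylboration. It gives the syn 14-O-MOM 15-alcohol F3.
  - Mild MOM cleavage (TMSOTf, 2,2′-bipyridyl, CH2Cl2, 0 °C, then water) comes back to the route at 17.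

**Step 4.**
- What may go wrong: C–H silylation of a silyl ether derived from a secondary alcohol may stall; groups on silicon may redistribute; the ketal may lose methanol at 100 °C; another methyl group may be attacked.
- Fallback, setting out from 4:
  - The hypoiodite reaction (PhI(OAc)2, I2, visible light, cyclohexane) generates the 6α-alkoxy radical. Its 1,5-hydrogen atom transfer from C18 and ring closure give the 6α,18-epoxide F4.
  - RuCl3 (cat.)/NaIO4 oxidises the ether CH2 to the 18,6α-lactone F5.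
  - LiAlH4 in THF reduces it to 7, where the route is rejoined; 7 is then isolated and hydrolysed as in the second stage of step 5.

**Step 13.**
- What may go wrong: facial selectivity may be poor because the two ketone substituents are similar in size; the ene-dicarbonyl unit may undergo conjugate reduction; C15 may epimerise by enolisation.
- Fallback, setting out from 18, replaces hydride delivery by catalyst-controlled proton delivery:
  - C–H borylation of the only free furan α-position ([Ir(cod)OMe]2, 4,4′-di-tert-butyl-2,2′-bipyridine, 13, THF) gives the 2′-borylfuran F6.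
  - NaBO3·4H2O in THF/H2O gives, through the 2-hydroxyfuran tautomer, the β,γ-unsaturated lactone F7.
  - Organocatalytic asymmetric olefin isomerisation of β,γ- to α,β-butenolides by proton transfer, with a 6′-hydroxy cinchona alkaloid base in CH2Cl2 at low temperature, sets C5′ and comes back to the route at 23.

## Further compounds

F1 | step 9 | 6α,8α,18-tris(triethylsilyloxy)-15-norlabd-13(16)-en-14-ol | C=C(CC[C@@H]1[C@@]2(C)CCC[C@@](C)(CO[Si](CC)(CC)CC)[C@@H]2[C@@H](O[Si](CC)(CC)CC)C[C@@]1(C)O[Si](CC)(CC)CC)CO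
F2 | step 9 | 14-O-methoxymethyl ether of F1 | C=C(CC[C@@H]1[C@@]2(C)CCC[C@@](C)(CO[Si](CC)(CC)CC)[C@@H]2[C@@H](O[Si](CC)(CC)CC)C[C@@]1(C)O[Si](CC)(CC)CC)COCOC
F3 | step 9 | (14S,15R)-14-O-methoxymethyl-15-(3-methylfuran-2-yl)-15-ol | C=C(CC[C@@H]1[C@@]2(C)CCC[C@@](C)(CO[Si](CC)(CC)CC)[C@@H]2[C@@H](O[Si](CC)(CC)CC)C[C@@]1(C)O[Si](CC)(CC)CC)[C@H](OCOC)[C@@H](O)c1occc1C
F4 | step 4 | 6α,18-epoxy ketal (tetrahydrofuran on C4–C5–C6) | CO[C@]1(C)CC[C@@H]2[C@@]3(C)CCC[C@@](C)(C4)[C@@H]3[C@@H](O4)C[C@@]2(C)O1
F5 | step 4 | 18,6α-lactone ketal | CO[C@]1(C)CC[C@@H]2[C@@]3(C)CCC[C@@](C)(C4=O)[C@@H]3[C@@H](O4)C[C@@]2(C)O1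
F6 | step 13 | 2′-(pinacolboryl) derivative of furan 18 | C=C(CC[C@@H]1[C@@]2(C)CCC[C@@](C)(CO[Si](CC)(CC)CC)[C@@H]2[C@@H](O[Si](CC)(CC)CC)C[C@@]1(C)O[Si](CC)(CC)CC)[C@H](O[Si](CC)(CC)CC)[C@@H](O[Si](CC)(CC)CC)c1oc(B2OC(C)(C)C(C)(C)O2)cc1C
F7 | step 13 | β,γ-unsaturated lactone (4′-methyl-2(3H)-furanone) | C=C(CC[C@@H]1[C@@]2(C)CCC[C@@](C)(CO[Si](CC)(CC)CC)[C@@H]2[C@@H](O[Si](CC)(CC)CC)C[C@@]1(C)O[Si](CC)(CC)CC)[C@H](O[Si](CC)(CC)CC)[C@@H](O[Si](CC)(CC)CC)C1=C(C)CC(=O)O1
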